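**Plan**
- Locants: flavanone numbering (O1, C2–C4, C4a, C5–C8, C8a) plus C1′ (OCH2), C2′ (CH), C3′ (CMe2). The retrosynthesis cuts O1–C8a and O–C6 (two late C–O bonds), then C5–C4a and C8–C8a of the carbocyclic cage.
- Enabling feature: the bicyclo[2.2.2]octene (bridgeheads C5 and C8) has a single C=C, C4a=C8a, and both pyranone links (C4 on C4a, O1 on C8a) sit on it. These two carbons can therefore come from a bromoalkynone that adds across C5 and C8 of a cyclohexa-1,3-diene oxygenated at C5 and C7.
- Forward: dimedone gives diene 9, in which an acetonide ties C5–O to C1′–O and so fixes the enol regiochemistry and the diene conformation. The (R)-hydroxy ester gives bromoynone 14. The [4+2] step builds the cage (15); C6 bromination and release of three hydroxyls then close the tetrahydrofuran (O–C6) and the pyranone (O1–C8a) in the last step.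
- Stereochemistry: C2 from the commercial (R)-ester; C2′ from a ligand-controlled hydroxymethylation; C5 and C8 from the diene face opposite the pseudo-axial C3′ methyl; C6 from bromination syn to the C4a=C8a bridge followed by SN2 inversion by the C1′ oxygen.

Key step: step 12

Assumption: in step 4 the (S,S)-ligand is taken to deliver the (R)-alcohol; if the sense of induction is the opposite, the (R,R)-ligand is used instead.

**Route**

Step 1
Reactants: 1 dimedone (5,5-dimethylcyclohexane-1,3-dione)
Product: 2 2,5,5-trimethylcyclohexane-1,3-dione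
Conditions: MeI, KOH, H2O/MeOH, reflux
Reagents that add atoms: iodomethane, CI
Why: C-methylation of the stabilised 1,3-dione enolate (enolate alkylation) places the future C6 methyl between the two carbonyls; no stereocentre is formed.

Step 2
Reactants: 2 2,5,5-trimethylcyclohexane-1,3-dione
Product: 3 3-(benzyloxy)-2,5,5-trimethylcyclohex-2-en-1-one
Conditions: BnOH, TsOH·H2O (cat.), toluene, reflux, Dean–Stark trap
Reagents that add atoms: benzyl alcohol, OCc1ccccc1
Why: Acid-catalysed vinylogous esterification with azeotropic removal of water can give only one enol ether from the symmetrical dione, and the benzyl group is later removable by hydrogenolysis without acid or base.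

Step 3
Reactants: 3 3-(benzyloxy)-2,5,5-trimethylcyclohex-2-en-1-one
Product: 4 1-(benzyloxy)-2,5,5-trimethyl-3-(trimethylsilyloxy)cyclohexa-1,3-diene
Conditions: LiN(i-Pr)2, THF, −78 °C; TMSCl, −78 → 0 °C; non-aqueous work-up
Reagents that add atoms: chlorotrimethylsilane, C[Si](C)(C)Cl
Why: Kinetic α′-deprotonation of the 3-alkoxyenone by the carbonyl-bound amide base and O-silylation (silyl enol ether formation) give the cross-conjugated silyl dienol ether whose nucleophilic carbon is the future C2′.

Step 4
Reactants: 4 1-(benzyloxy)-2,5,5-trimethyl-3-(trimethylsilyloxy)cyclohexa-1,3-diene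
Product: 5 (R)-3-(benzyloxy)-6-(hydroxymethyl)-2,5,5-trimethylcyclohex-2-en-1-one
Conditions: aq. HCHO, Sc(OTf)3 (10 mol %), (S,S)-6,6′-bis(1-hydroxy-2,2-dimethylpropyl)-2,2′-bipyridine (12 mol %), DME/H2O 9:1, −20 °C
Reagents that add atoms: formaldehyde, C=O
Why: Catalytic asymmetric Mukaiyama aldol (hydroxymethylation) of a silicon enolate with aqueous formaldehyde, in which the chiral Sc(OTf)3–bipyridine complex selects the enolate face and so should set C2′ as (R).

Step 5
Reactants: 5 (R)-3-(benzyloxy)-6-(hydroxymethyl)-2,5,5-trimethylcyclohex-2-en-1-one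
Product: 7 (4aR)-2,2,5,5,8-pentamethyl-4,4a,5,6-tetrahydro-7H-1,3-benzodioxin-7-one, via hydroxymethyl dione 6 (not isolated)
Conditions: H2 (1 atm), Pd/C, EtOAc, 23 °C; filter, concentrate; then 2-methoxypropene, PPTS (cat.), CH2Cl2, 0 °C
Reagents that add atoms: 2-methoxypropene, COC(C)=C
Why: Hydrogenolysis of the benzyl vinylogous ester frees the dione, and kinetic acetonide formation ties the C1′ hydroxyl to the only enol oxygen it can reach in a six-membered ring (C5–O), which fixes the enol ether at C5 and leaves the C7 ketone with C8H2 as its only α′ position; C2′ is not touched and no stereocentre is formed.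

Step 6
Reactants: 7 (4aR)-2,2,5,5,8-pentamethyl-4,4a,5,6-tetrahydro-7H-1,3-benzodioxin-7-one
Product: 8 (4aR)-2,2,5,5,6,8-hexamethyl-4,4a,5,6-tetrahydro-7H-1,3-benzodioxin-7-one (both epimers at the new methyl-bearing carbon, target C8)
Conditions: LiN(i-Pr)2, THF, −78 °C; MeI, DMPU, −78 → 0 °C
Reagents that add atoms: iodomethane, CI
Why: Stork–Danheiser α′-alkylation: the amide base removes a C8 proton next to the C7 ketone in preference to the hindered γ C2′–H and MeI alkylates the cross-conjugated enolate; the C8 centre forms as an epimer mixture that is planarised in step 7.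

Step 7
Reactants: 8 (4aR)-2,2,5,5,6,8-hexamethyl-4,4a,5,6-tetrahydro-7H-1,3-benzodioxin-7-one
Product: 9 (4aR)-7-(tert-butyldimethylsilyloxy)-2,2,5,5,6,8-hexamethyl-4a,5-dihydro-4H-1,3-benzodioxine (diene C5=C6–C7=C8 in target locants)
Conditions: LiN(i-Pr)2, THF, −78 → −30 °C; TBSCl, DMPU, −78 → 23 °C; Et3N-buffered work-up
Reagents that add atoms: tert-butyl(chloro)dimethylsilane, CC(C)(C)[Si](C)(C)Cl
Why: A second carbonyl-directed kinetic enolisation removes the remaining C8–H and O-silylation (silyl enol ether formation) gives the 5-alkoxy-7-silyloxy diene without disturbing the γ C2′ stereocentre.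

Step 8
Reactants: 10 ethyl (R)-3-hydroxy-3-phenylpropanoate
Product: 11 ethyl (R)-3-phenyl-3-(triethylsilyloxy)propanoate
Conditions: TESCl, imidazole, CH2Cl2, 0 → 23 °C
Reagents that add atoms: chlorotriethylsilane, CC[Si](CC)(CC)Cl
Why: Standard silylation of the secondary benzylic alcohol; the triethylsilyl ether survives the organomagnesium steps and later falls in the same mild acid treatment as the acetonide, and C2 is untouched.

Step 9
Reactants: 11 ethyl (R)-3-phenyl-3-(triethylsilyloxy)propanoate
Product: 12 (R)-N-methoxy-N-methyl-3-phenyl-3-(triethylsilyloxy)propanamide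
Conditions: MeNHOMe·HCl, i-PrMgCl, THF, −20 → 0 °C
Reagents that add atoms: N,O-dimethylhydroxylamine hydrochloride, CNOC.Cl
Why: Ester aminolysis with the chloromagnesium amide of N,O-dimethylhydroxylamine (Weinreb amide formation) proceeds at low temperature, where β-elimination of the silyloxy group is not expected.

Step 10
Reactants: 12 (R)-N-methoxy-N-methyl-3-phenyl-3-(triethylsilyloxy)propanamide
Product: 13 (R)-5-phenyl-5-(triethylsilyloxy)pent-1-yn-3-one
Conditions: HC≡CMgBr, THF, −78 → 0 °C; inverse quench into cold aq. NaHSO4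
Reagents that add atoms: ethynylmagnesium bromide, C#C[Mg]Br
Why: Weinreb ketone synthesis: the chelated tetrahedral adduct prevents a second addition, and the acidic inverse quench keeps the released N,O-dimethylhydroxylamine from adding to the ynone.

Step 11
Reactants: 13 (R)-5-phenyl-5-(triethylsilyloxy)pent-1-yn-3-one
Product: 14 (R)-1-bromo-5-phenyl-5-(triethylsilyloxy)pent-1-yn-3-one
Conditions: NBS, AgNO3 (10 mol %), acetone, 23 °C, dark
Reagents that add atoms: N-bromosuccinimide, O=C1CCC(=O)N1Br
Why: Silver-catalysed electrophilic bromination of the terminal alkyne with NBS (through the silver acetylide) gives the 1-bromoalkyne and leaves ketone and silyl ether alone.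

Step 12
Reactants: 9 (4aR)-7-(tert-butyldimethylsilyloxy)-2,2,5,5,6,8-hexamethyl-4a,5-dihydro-4H-1,3-benzodioxine; 14 (R)-1-bromo-5-phenyl-5-(triethylsilyloxy)pent-1-yn-3-one
Product: 15 Diels–Alder adduct: bicyclo[2.2.2]octa-2,5-diene with bridgeheads C5 (acetonide oxygen) and C8 (methyl); bridges C6(Me)=C7(OTBS), C4a[(R)-3-phenyl-3-(triethylsilyloxy)propanoyl]=C8a(Br) and C2′H–C3′Me2; dioxane C5–O–CMe2–O–C1′H2–C2′ with C1′ on the side of the C6=C7 bridge
Conditions: toluene (1 M), BHT (cat.), 60 °C, sealed tube
Reagents that add atoms: none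
Why: A thermal, concerted but asynchronous normal-demand [4+2] cycloaddition joins the nucleophilic diene terminus C8 (β to the C7 silyloxy group and vinylogously activated by the C5 alkoxy group) to the bromine-bearing β-carbon C8a of the ynone and C5 to the α-carbon C4a; the closest known reaction type is the Diels–Alder reaction of 1-alkoxy-3-silyloxycyclohexa-1,3-dienes with alkynones and 3-halopropiolates. The one ring that closes, C5–C6–C7–C8–C8a–C4a, forms suprafacially on both partners in a single [4+2] event and completes the bicyclo[2.2.2]octa-2,5-diene. The new stereocentres C5 and C8 are set together by the diene face that is attacked: the fused dioxane holds C1′ pseudo-equatorial and C2′–H pseudo-axial, the pseudo-axial C3′ methyl therefore covers the opposite face, and the ynone adds on the C2′–H face so that C1′ ends over the C6=C7 bridge, while C2 and C2′ are carried through unchanged. Regioselectivity is required and is secured by the matched polarisation of the 5-alkoxy-7-silyloxy diene and the ynone. Chemoselectivity is also required (retention of the C8a bromide and of the saturated C2′–C3′ bridge) and is secured by the absence of a Lewis acid, which avoids stepwise addition–elimination, and by a temperature well below that of Alder–Rickert cycloreversion; the bridgehead position of the C5 oxygen rules out β-elimination of the acetal.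

Step 13
Reactants: 15 Diels–Alder adduct
Product: 16 C6-bromo C7-ketone: as 15 but with C7 as a ketone and C6 bearing methyl and bromine, bromine on the side of the C4a=C8a bridge
Conditions: NBS, THF, −78 → 0 °C
Reagents that add atoms: N-bromosuccinimide, O=C1CCC(=O)N1Br
Why: Electrophilic α-bromination of the silyl enol ether: bromine should add to C6 on the face syn to the C4a=C8a bridge because the other face is covered by C1′H2 and a C3′ methyl, which sets C6 with bromine anti to the C1′ oxygen.

Step 14
Reactants: 16 C6-bromo C7-ketone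
Product: 18 CNP0322161.2 (target), via triol dibromide 17 (not isolated)
Conditions: PPTS, MeOH, 23 → 40 °C; concentrate; then K2CO3, MeCN, 0 → 23 °C
Reagents that add atoms: none
Why: Acid methanolysis frees the C2, C5 and C1′ hydroxyls, after which carbonate triggers an intramolecular Williamson etherification (5-exo-tet SN2 at the α-keto tertiary bromide with inversion at C6, the carbonyl π system lying parallel to the substitution axis) and a 6-endo oxa-Michael addition–elimination at the β-bromoenone (C2 retained), while retro-aldol at C5 is disfavoured because the C5–C6 bond lies in the nodal plane of the C7 carbonyl.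

**Compound list**

1 | dimedone (5,5-dimethylcyclohexane-1,3-dione) | CC1(C)CC(=O)CC(=O)C1 | starting material
2 | 2,5,5-trimethylcyclohexane-1,3-dione | CC1C(=O)CC(C)(C)CC1=O | intermediate
3 | 3-(benzyloxy)-2,5,5-trimethylcyclohex-2-en-1-one | CC1(C)CC(=O)C(C)=C(OCc2ccccc2)C1 | intermediate
4 | 1-(benzyloxy)-2,5,5-trimethyl-3-(trimethylsilyloxy)cyclohexa-1,3-diene | CC1(C)CC(OCc2ccccc2)=C(C)C(O[Si](C)(C)C)=C1 | intermediate
5 | (R)-3-(benzyloxy)-6-(hydroxymethyl)-2,5,5-trimethylcyclohex-2-en-1-one | CC1(C)CC(OCc2ccccc2)=C(C)C(=O)[C@H]1CO | intermediate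
6 | (R)-4-(hydroxymethyl)-2,5,5-trimethylcyclohexane-1,3-dione (enolised in solution; C2 not defined) | CC1(C)CC(=O)C(C)C(=O)[C@H]1CO | intermediate
7 | (4aR)-2,2,5,5,8-pentamethyl-4,4a,5,6-tetrahydro-7H-1,3-benzodioxin-7-one (acetonide across C5–O and C1′–O, ketone at C7) | CC1(C)CC(=O)C(C)=C2OC(C)(C)OC[C@@H]12 | intermediate
8 | (4aR)-2,2,5,5,6,8-hexamethyl-4,4a,5,6-tetrahydro-7H-1,3-benzodioxin-7-one, both epimers at target C8 | CC1(C)C(C)C(=O)C(C)=C2OC(C)(C)OC[C@@H]12 | intermediate
9 | (4aR)-7-(tert-butyldimethylsilyloxy)-2,2,5,5,6,8-hexamethyl-4a,5-dihydro-4H-1,3-benzodioxine | CC1(C)[C@@H]2COC(C)(C)OC2=C(C)C(O[Si](C)(C)C(C)(C)C)=C1C | intermediate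
10 | ethyl (R)-3-hydroxy-3-phenylpropanoate | CCOC(=O)C[C@H](c1ccccc1)O | starting material
11 | ethyl (R)-3-phenyl-3-(triethylsilyloxy)propanoate | CCOC(=O)C[C@H](c1ccccc1)O[Si](CC)(CC)CC | intermediate
12 | (R)-N-methoxy-N-methyl-3-phenyl-3-(triethylsilyloxy)propanamide | CON(C)C(=O)C[C@H](c1ccccc1)O[Si](CC)(CC)CC | intermediate
13 | (R)-5-phenyl-5-(triethylsilyloxy)pent-1-yn-3-one | C#CC(=O)C[C@H](c1ccccc1)O[Si](CC)(CC)CC | intermediate
14 | (R)-1-bromo-5-phenyl-5-(triethylsilyloxy)pent-1-yn-3-one | BrC#CC(=O)C[C@H](c1ccccc1)O[Si](CC)(CC)CC | intermediate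
15 | Diels–Alder adduct: bicyclo[2.2.2]octa-2,5-diene with C5–O/C1′–O acetonide, C6-methyl C7-OTBS enol ether, C8a bromide, C4a (R)-3-phenyl-3-(triethylsilyloxy)propanoyl group; C5, C8 and C2′ as in the target | CC1(C)[C@@H]2COC(C)(C)O[C@]23C(C)=C(O[Si](C)(C)C(C)(C)C)[C@@]1(C)C(Br)=C3C(=O)C[C@H](c1ccccc1)O[Si](CC)(CC)CC | intermediate
16 | C6-bromo C7-ketone of 15 (bromine syn to the C4a=C8a bridge, methyl toward C2′) | CC1(C)[C@@H]2COC(C)(C)O[C@]23[C@@](C)(Br)C(=O)[C@@]1(C)C(Br)=C3C(=O)C[C@H](c1ccccc1)O[Si](CC)(CC)CC | intermediate
17 | triol dibromide: 16 with free C2, C5 and C1′ hydroxyls | CC1(C)[C@H](CO)[C@]2(O)[C@@](C)(Br)C(=O)[C@@]1(C)C(Br)=C2C(=O)C[C@H](c1ccccc1)O | intermediate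
18 | CNP0322161.2 | CC1(C)[C@@H]2CO[C@]3(C)C(=O)[C@@]1(C)C1=C(C(=O)C[C@H](c4ccccc4)O1)[C@]23O | target

**Step count and risks**

Total steps: 14. Longest linear sequence: 10 (steps 1–7, then 12–14); steps 8–11 form the four-step ynone branch.

Step 4. The risk is insufficient enantiofacial discrimination at the neopentyl-type C2′, together with protodesilylation of the silyl dienol ether back to 3. Any minor enantiomer that survives would become a separable diastereomer of 15 after step 12, but a low ratio wastes material. Fallback by resolution instead of catalytic induction: setting out from 4, ligand-free hydroxymethylation (Yb(OTf)3, aq. HCHO, THF) gives the racemic hydroxymethyl ketone F1. The conditions of step 5 convert it through the racemic dione F2 (not isolated) into the racemic acetonide F3, which is configurationally robust. Preparative chromatography on a chiral stationary phase separates 7 from the unwanted (4aS)-acetonide F4, and the route is rejoined at 7.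

Step 12. The risk is a sluggish cycloaddition at two fully substituted diene termini, with conjugate addition–elimination at the bromoalkyne (loss of bromide, alkynylation at C8) or erosion of facial selectivity if the reaction has to be forced. Fallback with a bromine-free dienophile and a later oxidation-level adjustment: setting out from 9 and 13, the less hindered terminal ynone should give the bromine-free adduct F5 (C8a–H) with the same regiochemistry and facial sense. NBS as in step 13 gives the C6-bromo ketone F6, and PPTS/MeOH gives the triol F7. K2CO3 in MeCN closes only the ether to the tetrahydrofuran-closed hydroxy enone F8. A Wacker-type oxidative 6-endo cyclisation with divalent palladium (PdCl2(MeCN)2 cat., CuCl, Na2HPO4, O2, DME; oxypalladation then β-hydride elimination) then forms the O1–C8a bond, and the route is rejoined at 18.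

Step 14. The risk is dehydrobromination toward the C6 methyl group, or retro-aldol fragmentation of the base-exposed β-hydroxy ketone with loss of benzaldehyde, outrunning the two ring closures. Fallback by staging the closures and making the ether without base: setting out from 17, now isolated after the methanolysis stage, AgOTf with 2,6-di-tert-butylpyridine in CH2Cl2 at −20 °C ionises the tertiary C6–Br bond by halophilic activation. The C1′ hydroxyl, the only oxygen able to reach C6 and only from the C2′ side, captures it to give the tetrahydrofuran-closed bromoenone diol F9. Et3N in CH2Cl2 then closes the pyranone by addition–elimination, and the route is rejoined at 18.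

**Further compounds**

F1 | step 4 | racemic 3-(benzyloxy)-6-(hydroxymethyl)-2,5,5-trimethylcyclohex-2-en-1-one | CC1(C)CC(OCc2ccccc2)=C(C)C(=O)C1CO
F2 | step 4 | racemic 4-(hydroxymethyl)-2,5,5-trimethylcyclohexane-1,3-dione | CC1(C)CC(=O)C(C)C(=O)C1CO
F3 | step 4 | racemic 2,2,5,5,8-pentamethyl-4,4a,5,6-tetrahydro-7H-1,3-benzodioxin-7-one | CC1(C)CC(=O)C(C)=C2OC(C)(C)OCC12
F4 | step 4 | (4aS)-2,2,5,5,8-pentamethyl-4,4a,5,6-tetrahydro-7H-1,3-benzodioxin-7-one | CC1(C)CC(=O)C(C)=C2OC(C)(C)OC[C@H]12
F5 | step 12 | bromine-free Diels–Alder adduct of 9 and 13 (C8a–H) | CC1(C)[C@@H]2COC(C)(C)O[C@]23C(C)=C(O[Si](C)(C)C(C)(C)C)[C@@]1(C)C=C3C(=O)C[C@H](c1ccccc1)O[Si](CC)(CC)CC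
F6 | step 12 | C6-bromo C7-ketone of F5 | CC1(C)[C@@H]2COC(C)(C)O[C@]23[C@@](C)(Br)C(=O)[C@@]1(C)C=C3C(=O)C[C@H](c1ccccc1)O[Si](CC)(CC)CC
F7 | step 12 | triol of F6 (free C2, C5 and C1′ hydroxyls, C8a–H) | CC1(C)[C@H](CO)[C@]2(O)[C@@](C)(Br)C(=O)[C@@]1(C)C=C2C(=O)C[C@H](c1ccccc1)O
F8 | step 12 | tetrahydrofuran-closed hydroxy enone (O–C6 formed, C8a–H, C2–OH free) | CC1(C)[C@@H]2CO[C@]3(C)C(=O)[C@@]1(C)C=C(C(=O)C[C@H](c4ccccc4)O)[C@]23O
F9 | step 14 | tetrahydrofuran-closed bromoenone diol (O–C6 formed, C8a–Br, C2–OH free) | CC1(C)[C@@H]2CO[C@]3(C)C(=O)[C@@]1(C)C(Br)=C(C(=O)C[C@H](c4ccccc4)O)[C@]23O
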